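Qa enters chains slowly: after 15.0 h the beta run still holds 35% of it as free Qa.

| flask | Qa | Qc | remark | time |
|---|---|---|---|---|
| alpha | 0.50 M (fed, over 20 min) | 1.9 mol% | run made earlier |  |
| beta | 0.50 M (fed, over 20 min) | 3 mol% | run made earlier |  |
| zeta | 0.50 M (fed, over 20 min) | 3.5 mol% | run made earlier |  |
| north-west | 0.50 M (fed, over 20 min) | 3.8 mol% |  | 20 h |
| north | 0.50 M (fed, over 20 min) | 2 mol% |  | 20 h |

| run | time / h | Qb / % | Qa / % |
|---|---|---|---|
| alpha | 1.00 | 1 | 95 |
| alpha | 2.00 | 11 | 92 |
| alpha | 4.00 | 24 | 78 |
| alpha | 8.00 | 42 | 60 |
| alpha | 15.0 | 52 | 45 |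
| beta | 1.00 | 1 | 95 |
| beta | 2.00 | 16 | 84 |
| beta | 4.00 | 33 | 67 |
| beta | 8.00 | 52 | 46 |
| beta | 15.0 | 65 | 35 |
| zeta | 3.00 | 26 | 72 |
| zeta | 6.00 | 48 | 51 |
| zeta | 8.00 | 54 | 43 |
| zeta | 12.0 | 63 | 37 |
| zeta | 15.0 | 65 | 33 |

(scatter of a reading: 1.5 percentage points)

- the average divides the monomer in chains by the number of chains begun, living and dead together
- what was read earlier has a scatter of 1.5 percentage points, one standard deviation
- the earlier runs do not show the number of chains; that part of a forecast is a guess

- which of the two ends with the longer chains by the average number of monomer units in a chain (chains begun, living or dead) ("neither" if they lie within 10%) (north-west / north / neither)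
- average number of monomer units in a chain (chains begun, living or dead) at the end, north-west
- average number of monomer units in a chain (chains begun, living or dead) at the end, north

1. Start. The feed ends after 20 min, and at 1.00 h the beta run shows 1% of Qb. Between 1.00 h and 2.00 h Qb gains 15 percentage points, and between 2.00 h and 4.00 h it gains 17 points.

2. Knee. From 4.00 h to 8.00 h the beta run gains 19 points, slower per hour than before.

3. Crossing. Qb passes Qa between 4.00 h and 8.00 h in the beta run, and between 8.00 h and 15.0 h in the alpha run, with its lower loading.

4. Level. None shows yet. The stretch of the zeta run from 8.00 h to 15.0 h, continued straight to 20 h, puts 72.9% in chains for north-west, its nearest loading. The alpha run, continued straight over the same stretch from 8.00 h to 15.0 h, gives 59.1% for north. These are rough readings of my own.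

5. Freeze the denominator. The runs do not show the chain count, so one chain per Qc charged is a guess. The average (number-average chain length) is then the reacted share times the full-conversion length, the units per chain once every Qa has reacted, one over the loading: 26.3 for north-west and 50.0 for north.

6. Own reckoning: 19.2 for north-west, 29.6 for north.

The forecast names north, with 19 (15 to 32) for north-west and 30 (24 to 50) for north. It reaches its shares by a fitted curve instead of straight lines, then proceeds by “Assuming one chain per Qc charged”.

The flask gives north: 19.5 for north-west, 30.9 for north.

    Qa + Qc → Qd + Qb (k = 1.70 L mol⁻¹ h⁻¹)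
    Qa + Qd → Qb + Qd, rate k2*[Qd]*[Qa] (k = 12.0 L mol⁻¹ h⁻¹)
    2 Qd → Qe (k = 11.0 L mol⁻¹ h⁻¹)

In north-west Qc stands at 0.0446% of its charge at 20.0 h, so the chain count has nearly stopped moving, and the full-conversion length 26.3 times the 74.1% reacted gives 19.5. North reacts less Qa, 61.9%, yet ends longer, and the difference in loading of Qc is the main reason: north gives 30.9 at its own loading and 19.5 at the loading of north-west, and its full-conversion length is 50.0. A neighbour of north-west with Qa at 0.20 M keeps the length 26.3 and, with 43% of Qa left, reckons to 15.0; that flask gives 15.1.

All runs come from a simulation with made-up constants; noise was put on by code.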